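1. I started from an invariant: each mono adduct holds one reagent and each double product two, so c(mono adduct) + 2 c(double product) counts the reagent taken up by the starting material. Divided by the starting material charged, this balance folds the charges into one number, the equivalents e, reagent charged per starting material charged: 1.10 for this flask.

| setting | Friday's | Monday's | Tuesday's | flask |
|---|---|---|---|---|
| starting material | 0.020 M | 0.020 M | 0.030 M | 0.020 M |
| reagent | 0.031 M (fed, over 1.5 h) | 0.048 M (fed, over 1.5 h) | 0.022 M (fed, over 1.5 h) | 0.0220 M (fed, over 1.5 h) |
| remark | run made earlier | run made earlier | run made earlier |  |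
| time |  |  |  | 50 h |

| run | time / h | mono adduct / % | double product / % |
|---|---|---|---|
| Friday's | 0.417 | 9.9 | 1.5 |
| Friday's | 2.00 | 15.5 | 51.2 |
| Friday's | 8.00 | 10.4 | 72.3 |
| Friday's | 40.0 | 10.7 | 72.8 |
| Monday's | 0.417 | 11.6 | 3.6 |
| Monday's | 2.00 | 7.4 | 74.3 |
| Monday's | 8.00 | 2.0 | 99.2 |
| Monday's | 40.0 | 0 | 100.5 |
| Tuesday's | 0.417 | 6.1 | 0 |
| Tuesday's | 2.00 | 20.6 | 23.9 |
| Tuesday's | 8.00 | 20.7 | 27.2 |
| Tuesday's | 40.0 | 22.5 | 26.2 |

(each reading ± 1 percentage point)

- the earlier runs were read with a standard deviation of 1 percentage point

- time up to 50 h at which mono adduct stands highest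
- the amount of mono adduct, in percent of the starting material charged, at that time

2. I tested it on the last readings. Friday's sum stood at 156% against e = 1.55. Monday's, with e = 2.40, stopped at 201%.

3. One number gives this sum but not the split. I read the split across runs: final mono adduct went from 22.5% on Tuesday's, e = 0.733, to 10.7% on Friday's. Interpolating at this flask's e gave 17.2%.

4. The same interpolation at 2.00 h gave 18.3%, higher than the final value, though within about the scatter of 1 point. I therefore expected a peak near or before that time, but e gave me no height for it.

5. The forecast gave 21.7% at 1.6 h, and said the flask “passes this peak”.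

6. The flask gave 19.9% at 1.47 h, so the forecast held.

    starting material + reagent → mono adduct + by-product (k = 4.84 M⁻¹ min⁻¹)
    reagent + mono adduct → double product + by-product (k = 3.03 M⁻¹ min⁻¹)
    reagent → decomposition product (k = 1.03 × 10⁻⁴ min⁻¹)
    starting material ⇌ dormant form (K = 3.10, k = 0.183 min⁻¹)

At 50.0 h this flask held 17.3% mono adduct and 46.1% double product, a sum of 110% against e = 110%. Reagent, the limiting reagent, stood at 0%, and the dormant form, which e does not show, at 27.6%. The neighbouring flask, with 0.037 M of reagent, has e = 1.85 equiv, and its sum came to 184%. Interpolating from Friday's final value down to zero at e = 2 gave 3.57%, and the neighbouring flask ended with 3.73% mono adduct.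

(The numbers in the tables were computed with constants of no real substance, noise included.)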